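The data are simulated from invented constants; the scatter is artificial.

A small charge of electrophile, with nucleophile fed in and free base beside it, is followed on Tuesday and is to be read at 3.0 d; Wednesday's run had more base.

| flask | electrophile | nucleophile | free base | remark | time |
|---|---|---|---|---|---|
| Tuesday's | 0.50 M | 1 equiv (fed, over 3.0 h) | 1 equiv | the very flask that is asked about, followed so far |  |
| Wednesday's | 0.50 M | 1 equiv (fed, over 3.0 h) | 1.5 equiv | run made earlier |  |
| flask | 0.50 M | 1.00 equiv (fed, over 3.0 h) | 1.00 equiv |  | 3.0 d |

Tuesday's run (percent of the electrophile charged)

| time / h | electrophile / % | target / % |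
|---|---|---|
| 6.00 | 73.3 | 26.2 |
| 12.0 | 57.3 | 42.2 |
| 20.0 | 48.0 | 51.6 |
| 25.0 | 44.7 | 55.5 |
| 30.0 | 42.5 | 57.8 |
| 40.0 | 39.9 | 61.8 |

Wednesday's run (percent of the electrophile charged)

| time / d | electrophile / % | target / % |
|---|---|---|
| 0.250 | 73.6 | 26.6 |
| 0.417 | 60.8 | 38.3 |
| 0.625 | 52.0 | 47.5 |
| 1.04 | 43.5 | 56.7 |
| 1.67 | 39.2 | 61.2 |
| 3.00 | 36.1 | 64.5 |

(standard deviation of a reading: 0.5 percentage points)

- part of the electrophile that has reacted at 3.0 d
- share of the unused nucleophile that is free and not bound as protonated nucleophile, at 3.0 d

- the earlier runs do not show how much of nucleophile is bound; that part of a forecast is a guess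

In both runs electrophile and target add up to about the charge, so I treated the flask as one reaction of equal charges, where the odds of conversion, reacted over unreacted, grow in proportion to time. Tuesday's first reading, with time counted from mid-feed, gives those odds a rate of 0.0809 /h. Multiplied by the time up to 3.0 d, this makes 5.71, the Damköhler number: the time available, in units of the time such a pair, slowing as it is used up, needs to go half way. Its logarithm is 0.757, and it promises 85.1% reacted.

One number was not enough. On logarithmic axes the odds should climb against time with slope one, but Tuesday's last two readings give 0.357. Carrying that slope forward from the last reading, I reckoned odds of 1.87, or 65.1% reacted. The free share the readings do not show, so I put no number on it.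

The forecast said 63.5% reacted, a little less than my figure, and 7% free, reasoning: “Extra base barely helps, so the nucleophile is being tied up progressively.”

The flask gave 63.9% and 5.36%, so the forecast held on both.

    2 free base → self-condensation product (k = 0.680 /M/h)
    nucleophile + acid set free ⇌ protonated nucleophile, settled at all times (K = 940 /M)
    acid set free + free base ⇌ salt of the base, settled at all times (K = 9100 /M)
    electrophile + nucleophile → acid set free + target (k = 0.170 /M/h)

The flask's odds fall short of 5.71 by a factor of 3.23. Two steps together hold it back: against 63.9%, the run without the parking of nucleophile as protonated nucleophile reached 85.7%, and the run without the self-condensation of free base 83.3%.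

At 0.20 M of electrophile the number falls with the concentration to 2.28, promising 69.5%. That neighbour flask computed 58.9%, its odds short by a factor of 1.59.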